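At late times the two earlier runs lie on top of each other. At 12.0 h Monday's flask reads 11.1% of target and Tuesday's 11.2%, and at 20.0 h they read 6.9% and 7.0%. Yet Tuesday's flask was charged with protic impurity at 28.0% of the substrate charged, against 6.50% in Monday's.

in all of them: substrate 0.10 M
- Monday's: partner 2 equiv; protic impurity 0.0065 M; run made earlier
- Tuesday's: partner 2 equiv; protic impurity 0.028 M; run made earlier
- delta: partner 2.00 equiv; protic impurity 0.00500 M; time 20 h
- zeta: partner 2.00 equiv; protic impurity 0.0100 M; time 20 h
- alpha: partner 2.00 equiv; protic impurity 0.0200 M; time 20 h

- Monday's (time / h: target / %): 1.50: 25.3; 2.50: 25.2; 4.00: 23.1; 8.00: 16.1; 12.0: 11.1; 20.0: 6.9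
- Tuesday's (time / h: target / %): 3.00: 23.5; 6.00: 17.5; 10.0: 12.5; 12.0: 11.2; 15.0: 9.2; 20.0: 7.0

(readings scatter by 0.5 percentage points)

* amount of target at the end, in percent of the substrate charged for delta, zeta, alpha, in this order
* the shape of the row from first to last (rises, then falls / falls, then rises / hardly changes / rises all the way / falls all the way)

- the analysis behind the earlier runs scatters by 0.5 percentage points, standard deviation
- "hardly changes" means that all values lie within two and a half points (for a concentration: within two and a half percent of the largest)

My bench rule: when two runs with the same charges of substrate and partner read alike at the same late time, freeze that reading and read any flask between them in impurity the same at that time. I reckon the level and then how far the row may stray from it: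

level = midway between the end readings = 6.95%

gap between the end readings = 0.1 percentage points; scatter of such a gap = 0.71 points

width of the row over width of the runs = (20.0% − 5.00%) / (28.0% − 6.50%) = 0.698

(0.1 points + 0.71 points) × 0.698 = 0.56 points

That is my end swing: the span I allow the row's end readings, gap and scatter together, scaled to the row's width in impurity.

The rule stops at the edge of the two runs, and delta lies past that edge, with its impurity at 0.769 of Monday's. So delta is an extrapolation, by 0.0698 of the distance between the runs. I commit to a row near 6.95% that hardly changes, with the swing inside the margin given above.

The forecast differs from me. It gives 7.8%, 6%, 6.1%, shape falls, then rises, holding that “the equal endpoints probably straddle a minimum in target”. Its drop from delta to zeta, 1.8 points, is larger than my swing.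

The flask gives 6.74%, 6.73%, 6.71% of target: hardly changes.

    substrate + partner ⇌ target (K = 3.50 M⁻¹, k = 2.20 M⁻¹ h⁻¹)
    substrate + partner ⇌ isomer of the product (K = 120 M⁻¹, k = 1.00 M⁻¹ h⁻¹)
    partner → decomposition product (k = 6.00 × 10⁻⁴ h⁻¹)
    partner + protic impurity → quenched reagent (k = 3.70 M⁻¹ h⁻¹)

In alpha at 20.0 h, protic impurity, the limiting reagent of the quench, stands at 0.020% of its own charge against partner at 48% of its own, and the quench makes no difference worth reading to alpha's target. From delta to alpha the row falls 0.03 points, less than the end swing of 0.56 points. Scaled to the step from delta to zeta, the swing allows 0.19 points, and zeta stands 0.01 points below delta.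

The runs are simulated with constants of no real substance, noise included.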